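**Retrosynthetic overview**

1. The target is two (3S,4S)-trans-α,β-dibenzylbutyrolactones joined by a diaryl ether from the O3 oxygen of ring B (3-O-aryl, 4-OH, 5-OMe) to C4 of ring A; the last operations are O-debenzylation, O-methylation, dehydrogenation and decarboxylation.
2. The route rests on the 1,3,4-pattern of ring A: the lactonylmethyl carbon on C1, OMe on C3 and the ether oxygen on C4. Read backwards, C3 is a ketone carbon and C4 the aryloxy-bearing alkene carbon of a 5-alkyl-2-aryloxycyclohex-2-en-1-one, so ring A can be grown on the ring B oxygen.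
3. Key disconnection: the C1–C2 bond (Michael addition) and the C4–C5 bond (aldol condensation) of ring A, from enal 14 and the tert-butyl 4-aryloxyacetoacetate 24 of the ring B monomer.
4. Both partners come from one (S)-β-veratryl-γ-butyrolactone 9 (Evans alkylation, reduction, lactonisation). It is alkylated trans either with allyl bromide (then cross-metathesis with crotonaldehyde) or with benzylic bromide 19 made from 5-hydroxyvanillin.
5. Ring order: the butyrolactone ring (steps 1–4, used twice), then carbocycle A (step 14), which is aromatised in step 16.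

Key step: step 14

Remark on the chemistry: compounds 25 to 29 are carried as mixtures at the stereogenic sp3 carbons of the nascent ring A (no descriptors are given there) because step 16 flattens them, so either enantiomer of the amine catalyst in step 14 may be used.
Shorthand in names: LacCH2 = [(3S,4S)-4-(3,4-dimethoxybenzyl)-2-oxotetrahydrofuran-3-yl]methyl; ArBO = 2-(benzyloxy)-5-(LacCH2)-3-methoxyphenoxy. Ring A is numbered as in the target (C1 chain, C3 OMe, C4 ether oxygen).

**Route**

Step 1
Reactants: 1 3-(3,4-dimethoxyphenyl)propanoic acid; 2 (R)-4-benzyl-1,3-oxazolidin-2-one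
Product: 4 (R)-4-benzyl-3-[3-(3,4-dimethoxyphenyl)propanoyl]-1,3-oxazolidin-2-one, via mixed pivalic anhydride 3 (not isolated)
Conditions: PivCl, Et3N, THF, −20 °C; then 2, LiCl, −20 °C to rt
Reagents that add atoms: none
Why: N-acylation of the oxazolidinone through the mixed pivalic anhydride (LiCl/Et3N variant) is the standard way to load an Evans auxiliary and creates no stereocentre.

Step 2
Reactants: 4 (R)-4-benzyl-3-[3-(3,4-dimethoxyphenyl)propanoyl]-1,3-oxazolidin-2-one; 5 tert-butyl bromoacetate
Product: 7 tert-butyl (3S)-4-[(4R)-4-benzyl-2-oxo-1,3-oxazolidin-3-yl]-3-(3,4-dimethoxybenzyl)-4-oxobutanoate, via sodium enolate 6 (not isolated)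
Conditions: NaN(SiMe3)2, THF, −78 °C; then 5, −78 to −40 °C
Reagents that add atoms: none
Why: Evans alkylation, in which the chelated sodium (Z)-enolate is attacked by the bromoacetate on the face away from the C4 benzyl group of the (R)-auxiliary, sets the (S)-carbon that becomes C4 of both lactones.

Step 3
Reactants: 7 tert-butyl (3S)-4-[(4R)-4-benzyl-2-oxo-1,3-oxazolidin-3-yl]-3-(3,4-dimethoxybenzyl)-4-oxobutanoate
Product: 8 tert-butyl (3S)-3-(3,4-dimethoxybenzyl)-4-hydroxybutanoate
Conditions: LiBH4, MeOH (1.1 equiv), THF, 0 °C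
Reagents that add atoms: none
Why: Reductive auxiliary cleavage, in which LiBH4 reduces the activated exocyclic imide carbonyl to the primary alcohol chemoselectively beside the tert-butyl ester, leaves the stereocentre untouched and returns auxiliary 2.

Step 4
Reactants: 8 tert-butyl (3S)-3-(3,4-dimethoxybenzyl)-4-hydroxybutanoate
Product: 9 (4S)-4-(3,4-dimethoxybenzyl)dihydrofuran-2(3H)-one
Conditions: CF3CO2H, CH2Cl2, 0 °C to rt
Reagents that add atoms: none
Why: Acid-mediated lactonisation of the γ-hydroxy tert-butyl ester (loss of isobutene, then 5-exo-trig acyl substitution) closes the butyrolactone without touching the stereocentre.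

Step 5
Reactants: 9 (4S)-4-(3,4-dimethoxybenzyl)dihydrofuran-2(3H)-one; 10 allyl bromide
Product: 12 (3S,4S)-3-allyl-4-(3,4-dimethoxybenzyl)dihydrofuran-2(3H)-one, via lithium enolate 11 (not isolated)
Conditions: LiN(SiMe3)2, THF, −78 °C; then 10, −78 to −40 °C
Reagents that add atoms: none
Why: Lactone enolate alkylation, in which allyl bromide approaches the enolate anti to the C4 veratryl group, sets the new C3 centre trans (3S) under substrate control.

Step 6
Reactants: 12 (3S,4S)-3-allyl-4-(3,4-dimethoxybenzyl)dihydrofuran-2(3H)-one; 13 (E)-crotonaldehyde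
Product: 14 (E)-4-[(3S,4S)-4-(3,4-dimethoxybenzyl)-2-oxotetrahydrofuran-3-yl]but-2-enal
Conditions: 13 (5 equiv), second-generation Grubbs catalyst RuCl2(=CHPh)(PCy3)(H2IMes) (5 mol%), CH2Cl2, 40 °C
Reagents that add atoms: none
Why: Olefin cross-metathesis of the terminal alkene with an excess of the electron-poor partner crotonaldehyde should give the (E)-enal under thermodynamic control with loss of propene, and the lactone centres are not involved.

Step 7
Reactants: 15 3,4-dihydroxy-5-methoxybenzaldehyde (5-hydroxyvanillin)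
Product: 16 4-(benzyloxy)-3-hydroxy-5-methoxybenzaldehyde
Conditions: BnBr (1.05 equiv), Li2CO3, DMF, 45 °C
Reagents that add atoms: benzyl bromide, BrCc1ccccc1
Why: Williamson etherification with a weak base ionises only the more acidic 4-OH para to the aldehyde, so benzylation should be regioselective for O4.

Step 8
Reactants: 16 4-(benzyloxy)-3-hydroxy-5-methoxybenzaldehyde
Product: 17 4-(benzyloxy)-3-(tert-butyldimethylsilyloxy)-5-methoxybenzaldehyde
Conditions: TBSCl, imidazole, DMF, rt
Reagents that add atoms: tert-butyldimethylsilyl chloride, CC(C)(C)[Si](C)(C)Cl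
Why: Silylation of the remaining phenol with TBSCl and imidazole masks O3 for the reduction, bromination and enolate steps that follow.

Step 9
Reactants: 17 4-(benzyloxy)-3-(tert-butyldimethylsilyloxy)-5-methoxybenzaldehyde
Product: 18 [4-(benzyloxy)-3-(tert-butyldimethylsilyloxy)-5-methoxyphenyl]methanol
Conditions: NaBH4, THF–MeOH, 0 °C
Reagents that add atoms: none
Why: Hydride reduction of the aromatic aldehyde with NaBH4 at low temperature gives the benzylic alcohol and leaves the aryl silyl ether and the benzyl ether intact.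

Step 10
Reactants: 18 [4-(benzyloxy)-3-(tert-butyldimethylsilyloxy)-5-methoxyphenyl]methanol
Product: 19 4-(benzyloxy)-3-(tert-butyldimethylsilyloxy)-5-methoxybenzyl bromide
Conditions: CBr4, PPh3, CH2Cl2, 0 °C
Reagents that add atoms: carbon tetrabromide, BrC(Br)(Br)Br
Why: The Appel reaction converts the benzylic alcohol to the bromide under neutral conditions that spare the aryl silyl ether.

Step 11
Reactants: 9 (4S)-4-(3,4-dimethoxybenzyl)dihydrofuran-2(3H)-one; 19 4-(benzyloxy)-3-(tert-butyldimethylsilyloxy)-5-methoxybenzyl bromide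
Product: 21 (3S,4S)-3-[4-(benzyloxy)-3-(tert-butyldimethylsilyloxy)-5-methoxybenzyl]-4-(3,4-dimethoxybenzyl)dihydrofuran-2(3H)-one, via sodium enolate 20 (not isolated)
Conditions: 9, NaN(SiMe3)2, THF, −78 °C; then 19, −78 to −20 °C
Reagents that add atoms: none
Why: Lactone enolate alkylation, here through the more reactive sodium enolate to suit the bulkier, electron-rich benzylic bromide, in which the electrophile adds anti to the C4 veratryl group and so sets the (3S) centre trans under substrate control.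

Step 12
Reactants: 21 (3S,4S)-3-[4-(benzyloxy)-3-(tert-butyldimethylsilyloxy)-5-methoxybenzyl]-4-(3,4-dimethoxybenzyl)dihydrofuran-2(3H)-one
Product: 22 (3S,4S)-3-[4-(benzyloxy)-3-hydroxy-5-methoxybenzyl]-4-(3,4-dimethoxybenzyl)dihydrofuran-2(3H)-one
Conditions: Bu4NF, AcOH, THF, 0 °C
Reagents that add atoms: none
Why: Fluoride cleavage of the aryl silyl ether, buffered with acetic acid to protect the lactone and its α-centre, frees O3 of ring B.

Step 13
Reactants: 22 (3S,4S)-3-[4-(benzyloxy)-3-hydroxy-5-methoxybenzyl]-4-(3,4-dimethoxybenzyl)dihydrofuran-2(3H)-one; 23 tert-butyl 4-chloro-3-oxobutanoate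
Product: 24 tert-butyl 4-(ArBO)-3-oxobutanoate
Conditions: 23 (1.5 equiv), K2CO3, NaI (cat.), acetone, 50 °C
Reagents that add atoms: none
Why: Williamson etherification, in which the phenoxide displaces the halide of the α-halo ketone (SN2, iodide catalysis), is the known way from phenols and 4-chloroacetoacetates to 4-aryloxyacetoacetates, and K2CO3 is too weak to enolise the lactone.

Step 14
Reactants: 24 tert-butyl 4-(ArBO)-3-oxobutanoate; 14 (E)-4-[(3S,4S)-4-(3,4-dimethoxybenzyl)-2-oxotetrahydrofuran-3-yl]but-2-enal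
Product: 27 tert-butyl 3-(ArBO)-6-(LacCH2)-2-oxocyclohex-3-ene-1-carboxylate as a diastereomer mixture, via Michael adduct 25 (not isolated), via aldol 26 (not isolated)
Conditions: (S)-2-[diphenyl(trimethylsilyloxy)methyl]pyrrolidine (20 mol%), PhCO2H (20 mol%), toluene, rt; then TsOH·H2O (0.5 equiv), 40 °C
Reagents that add atoms: none
Why: The pyrrolidine catalyst condenses with enal 14 to an iminium ion, C2 of keto ester 24 (butanoate numbering, the carbon between the two carbonyl groups) adds to its β-carbon to give Michael adduct 25 after hydrolysis, and the enol on the aryloxy-bearing C4 side of the ketone then attacks the aldehyde to give aldol 26, which loses water under the acid finish so that the C=C lies between the aryloxy carbon and the former aldehyde carbon. The closest known reaction type is the amine-catalysed Michael–aldol condensation (Robinson-type annulation) of tert-butyl acetoacetates with enals to 2-oxocyclohexenecarboxylates, in which γ-substituted acetoacetates are known to close through the substituted γ-carbon. Ring A closes by a 6-(enolendo)-exo-trig aldol addition onto the aldehyde carbon, the only mode open to 25, since attack from C2 or from the aldehyde α-carbon would need a four-membered ring. The new sp3 centres at C1 and C2 of the future ring A (and at C4 and C5 in aldol 26) are not controlled and need not be, because steps 15 and 16 remove them all; the four lactone centres lie outside the reacting atoms. The step needs conjugate instead of carbonyl addition and C2 instead of C4 as the Michael donor: the bulky diphenyl(silyloxy)methyl group shields the iminium carbon against Knoevenagel condensation, and the far higher acidity of the C2–H fixes the donor, which is why the lactonylmethyl carbon sits 1,4 to the aryloxy carbon in the new ring and the ketone carbon is the one that will carry the methoxy group.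

Step 15
Reactants: 27 tert-butyl 3-(ArBO)-6-(LacCH2)-2-oxocyclohex-3-ene-1-carboxylate
Product: 29 2-(ArBO)-5-(LacCH2)cyclohex-2-en-1-one, via keto acid 28 (not isolated)
Conditions: TsOH·H2O (30 mol%), toluene, 80 °C
Reagents that add atoms: none
Why: Acid-catalysed loss of isobutene from the tert-butyl ester gives the β-keto acid, which decarboxylates thermally through its cyclic six-membered transition state, while the benzyl ether and the electron-poor aryl enol ether tolerate catalytic sulfonic acid.

Step 16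
Reactants: 29 2-(ArBO)-5-(LacCH2)cyclohex-2-en-1-one
Product: 31 2-(ArBO)-5-(LacCH2)phenol, via dienone 30 (not isolated)
Conditions: Pd(OCOCF3)2 (5 mol%), 2-(dimethylamino)pyridine (10 mol%), TsOH·H2O (20 mol%), O2 (1 atm), DMSO, 80 °C
Reagents that add atoms: none
Why: Palladium-catalysed aerobic dehydrogenation of a cyclohexenone, in which a divalent palladium enolate at the α'-carbon undergoes β-hydride elimination to the cross-conjugated dienone that tautomerises to the phenol while O2 reoxidises the catalyst, aromatises ring A without an electrophilic halogen that could attack the electron-rich arenes.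

Step 17
Reactants: 31 2-(ArBO)-5-(LacCH2)phenol
Product: 32 1-(ArBO)-2-methoxy-4-(LacCH2)benzene (the ring B O-benzyl ether of the target)
Conditions: MeI, K2CO3, acetone, 40 °C
Reagents that add atoms: iodomethane, CI
Why: Williamson O-methylation of the only free phenol installs the C3 methoxy group of ring A under conditions that neither open nor epimerise the lactones.

Step 18
Reactants: 32 1-(ArBO)-2-methoxy-4-(LacCH2)benzene
Product: 33 CNP0183104.1
Conditions: H2 (1 atm), Pd/C (10%), EtOAc–EtOH, rt
Reagents that add atoms: none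
Why: Hydrogenolysis of the benzyl aryl ether over Pd/C frees the ring B phenol, and the lactones, the diaryl ether and the methyl ethers are inert to these conditions.

**Compound list**

1 | 3-(3,4-dimethoxyphenyl)propanoic acid | COc1ccc(CCC(=O)O)cc1OC | starting material
2 | (R)-4-benzyl-1,3-oxazolidin-2-one | O=C1N[C@H](Cc2ccccc2)CO1 | starting material
3 | 3-(3,4-dimethoxyphenyl)propanoic pivalic anhydride | COc1ccc(CCC(=O)OC(=O)C(C)(C)C)cc1OC | intermediate
4 | (R)-4-benzyl-3-[3-(3,4-dimethoxyphenyl)propanoyl]-1,3-oxazolidin-2-one | COc1ccc(CCC(=O)N2[C@H](Cc3ccccc3)COC2=O)cc1OC | intermediate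
5 | tert-butyl bromoacetate | CC(C)(C)OC(=O)CBr | starting material
6 | sodium (Z)-enolate of 4 | COc1ccc(C/C=C(\[O-])N2[C@H](Cc3ccccc3)COC2=O)cc1OC.[Na+] | intermediate
7 | tert-butyl (3S)-4-[(4R)-4-benzyl-2-oxo-1,3-oxazolidin-3-yl]-3-(3,4-dimethoxybenzyl)-4-oxobutanoate | COc1ccc(C[C@@H](CC(=O)OC(C)(C)C)C(=O)N2[C@H](Cc3ccccc3)COC2=O)cc1OC | intermediate
8 | tert-butyl (3S)-3-(3,4-dimethoxybenzyl)-4-hydroxybutanoate | COc1ccc(C[C@@H](CC(=O)OC(C)(C)C)CO)cc1OC | intermediate
9 | (4S)-4-(3,4-dimethoxybenzyl)dihydrofuran-2(3H)-one | COc1ccc(C[C@@H]2COC(=O)C2)cc1OC | intermediate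
10 | allyl bromide | C=CCBr | starting material
11 | lithium enolate of 9 | COc1ccc(C[C@@H]2COC([O-])=C2)cc1OC.[Li+] | intermediate
12 | (3S,4S)-3-allyl-4-(3,4-dimethoxybenzyl)dihydrofuran-2(3H)-one | COc1ccc(C[C@@H]2COC(=O)[C@H]2CC=C)cc1OC | intermediate
13 | (E)-crotonaldehyde | C/C=C/C=O | starting material
14 | (E)-4-[(3S,4S)-4-(3,4-dimethoxybenzyl)-2-oxotetrahydrofuran-3-yl]but-2-enal | COc1ccc(C[C@@H]2COC(=O)[C@H]2C/C=C/C=O)cc1OC | intermediate
15 | 3,4-dihydroxy-5-methoxybenzaldehyde (5-hydroxyvanillin) | COc1cc(C=O)cc(O)c1O | starting material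
16 | 4-(benzyloxy)-3-hydroxy-5-methoxybenzaldehyde | COc1cc(C=O)cc(O)c1OCc1ccccc1 | intermediate
17 | 4-(benzyloxy)-3-(tert-butyldimethylsilyloxy)-5-methoxybenzaldehyde | COc1cc(C=O)cc(O[Si](C)(C)C(C)(C)C)c1OCc1ccccc1 | intermediate
18 | [4-(benzyloxy)-3-(tert-butyldimethylsilyloxy)-5-methoxyphenyl]methanol | COc1cc(CO)cc(O[Si](C)(C)C(C)(C)C)c1OCc1ccccc1 | intermediate
19 | 4-(benzyloxy)-3-(tert-butyldimethylsilyloxy)-5-methoxybenzyl bromide | COc1cc(CBr)cc(O[Si](C)(C)C(C)(C)C)c1OCc1ccccc1 | intermediate
20 | sodium enolate of 9 | COc1ccc(C[C@@H]2COC([O-])=C2)cc1OC.[Na+] | intermediate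
21 | (3S,4S)-3-[4-(benzyloxy)-3-(tert-butyldimethylsilyloxy)-5-methoxybenzyl]-4-(3,4-dimethoxybenzyl)dihydrofuran-2(3H)-one | COc1ccc(C[C@@H]2COC(=O)[C@H]2Cc2cc(O[Si](C)(C)C(C)(C)C)c(OCc3ccccc3)c(OC)c2)cc1OC | intermediate
22 | (3S,4S)-3-[4-(benzyloxy)-3-hydroxy-5-methoxybenzyl]-4-(3,4-dimethoxybenzyl)dihydrofuran-2(3H)-one | COc1ccc(C[C@@H]2COC(=O)[C@H]2Cc2cc(O)c(OCc3ccccc3)c(OC)c2)cc1OC | intermediate
23 | tert-butyl 4-chloro-3-oxobutanoate | CC(C)(C)OC(=O)CC(=O)CCl | starting material
24 | tert-butyl 4-[2-(benzyloxy)-5-{[(3S,4S)-4-(3,4-dimethoxybenzyl)-2-oxotetrahydrofuran-3-yl]methyl}-3-methoxyphenoxy]-3-oxobutanoate | COc1ccc(C[C@@H]2COC(=O)[C@H]2Cc2cc(OCC(=O)CC(=O)OC(C)(C)C)c(OCc3ccccc3)c(OC)c2)cc1OC | intermediate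
25 | tert-butyl 2-[(ArBO)acetyl]-3-(LacCH2)-5-oxopentanoate (Michael adduct, mixture at C2 and C3) | CC(C)(C)OC(=O)C(C(=O)COc1cc(C[C@@H]2C(=O)OC[C@H]2Cc2ccc(OC)c(OC)c2)cc(OC)c1OCc1ccccc1)C(CC=O)C[C@@H]1C(=O)OC[C@H]1Cc1ccc(OC)c(OC)c1 | intermediate
26 | tert-butyl 3-(ArBO)-4-hydroxy-6-(LacCH2)-2-oxocyclohexane-1-carboxylate (aldol, mixture at the four ring centres) | CC(C)(C)OC(=O)C1C(C[C@@H]2C(=O)OC[C@H]2Cc2ccc(OC)c(OC)c2)CC(O)C(Oc2cc(C[C@@H]3C(=O)OC[C@H]3Cc3ccc(OC)c(OC)c3)cc(OC)c2OCc2ccccc2)C1=O | intermediate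
27 | tert-butyl 3-(ArBO)-6-(LacCH2)-2-oxocyclohex-3-ene-1-carboxylate (mixture at C1 and C6) | CC(C)(C)OC(=O)C1C(C[C@@H]2C(=O)OC[C@H]2Cc2ccc(OC)c(OC)c2)CC=C(Oc2cc(C[C@@H]3C(=O)OC[C@H]3Cc3ccc(OC)c(OC)c3)cc(OC)c2OCc2ccccc2)C1=O | intermediate
28 | 3-(ArBO)-6-(LacCH2)-2-oxocyclohex-3-ene-1-carboxylic acid (mixture at C1 and C6) | OC(=O)C1C(C[C@@H]2C(=O)OC[C@H]2Cc2ccc(OC)c(OC)c2)CC=C(Oc2cc(C[C@@H]3C(=O)OC[C@H]3Cc3ccc(OC)c(OC)c3)cc(OC)c2OCc2ccccc2)C1=O | intermediate
29 | 2-(ArBO)-5-(LacCH2)cyclohex-2-en-1-one (mixture at C5) | O=C1CC(C[C@@H]2C(=O)OC[C@H]2Cc2ccc(OC)c(OC)c2)CC=C1Oc1cc(C[C@@H]2C(=O)OC[C@H]2Cc2ccc(OC)c(OC)c2)cc(OC)c1OCc1ccccc1 | intermediate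
30 | 2-(ArBO)-5-(LacCH2)cyclohexa-2,5-dien-1-one | O=C1C=C(C[C@@H]2C(=O)OC[C@H]2Cc2ccc(OC)c(OC)c2)CC=C1Oc1cc(C[C@@H]2C(=O)OC[C@H]2Cc2ccc(OC)c(OC)c2)cc(OC)c1OCc1ccccc1 | intermediate
31 | 2-(ArBO)-5-(LacCH2)phenol | Oc1cc(C[C@@H]2C(=O)OC[C@H]2Cc2ccc(OC)c(OC)c2)ccc1Oc1cc(C[C@@H]2C(=O)OC[C@H]2Cc2ccc(OC)c(OC)c2)cc(OC)c1OCc1ccccc1 | intermediate
32 | 1-(ArBO)-2-methoxy-4-(LacCH2)benzene (ring B O-benzyl ether of the target) | COc1cc(C[C@@H]2C(=O)OC[C@H]2Cc2ccc(OC)c(OC)c2)ccc1Oc1cc(C[C@@H]2C(=O)OC[C@H]2Cc2ccc(OC)c(OC)c2)cc(OC)c1OCc1ccccc1 | intermediate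
33 | CNP0183104.1 | COc1ccc(C[C@@H]2COC(=O)[C@H]2Cc2ccc(Oc3cc(C[C@@H]4C(=O)OC[C@H]4Cc4ccc(OC)c(OC)c4)cc(OC)c3O)c(OC)c2)cc1OC | target

**Step count**

Total: 18 steps. Longest linear sequence: 12 steps (steps 1–4, 11–13 and 14–18; the branch from 15 through steps 7–13 and 14–18 is equally long).

**Steps most likely to fail**

Step 14 (annulation). The cascade may stall after the conjugate addition because the adduct rests as its cyclic hemiacetal or dehydrates to a 4H-pyran. The keto ester may also add to the aldehyde carbon (Knoevenagel condensation, then oxa-electrocyclisation to a 2H-pyran), or the enal may be drained through γ-deprotonation to a dienamine and self-condensation. The fallback gives up the ring construction and forms the diaryl ether by copper catalysis. It sets out from lactone 9 and phenol 22. Lactone 9 is deprotonated to lithium enolate 11 (LiN(SiMe3)2, THF, −78 °C) and alkylated trans with commercial 4-bromo-3-methoxybenzyl bromide (COc1cc(CBr)ccc1Br) to give (3S,4S)-3-(4-bromo-3-methoxybenzyl)-4-(3,4-dimethoxybenzyl)dihydrofuran-2(3H)-one F1. Ullmann-type coupling of this aryl bromide with phenol 22 (CuI, N,N-dimethylglycine hydrochloride, Cs2CO3, dioxane, 90 °C) should give the diaryl ether directly. The fallback comes back to the route at 32, so that only step 18 remains.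

Step 16 (aromatisation). The second dehydrogenation may stop short, the catalyst may be held back by the chelating 2-aryloxy ketone, or the electron-rich phenol may be oxidised further under O2. The fallback is stepwise and sets out from enone 29. Soft enolisation (Me3SiOTf, Et3N, CH2Cl2, 0 °C) should give the cross-conjugated 3-(ArBO)-6-(LacCH2)-2-(trimethylsilyloxy)cyclohexa-1,3-diene F2. Saegusa–Ito oxidation with Pd(OAc)2 (1.1 equiv, MeCN–DMSO, rt) converts it to dienone 30 and zerovalent palladium, and the dienone tautomerises to the phenol. The fallback comes back at 31.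

Step 13 (ether formation with the chloro keto ester). The base may consume the chloro keto ester by self-condensation, and C-alkylation of the product keto ester may compete with O-alkylation of the ortho-substituted phenoxide. The fallback builds the keto ester after the ether bond and sets out from phenol 22. Alkylation with tert-butyl bromoacetate 5 (K2CO3, acetone, 50 °C) gives tert-butyl (ArBO)acetate F3. CF3CO2H in CH2Cl2 at rt frees (ArBO)acetic acid F4. 1,1'-Carbonyldiimidazole in THF gives 1-[(ArBO)acetyl]imidazole F5, which is not isolated. Mg(O2CCH2CO2tBu)2 (THF, rt to 40 °C, then dilute HCl) brings about the decarboxylative Claisen condensation (Masamune–Brooks homologation). The fallback comes back at 24.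

**Further compounds**

F1 | step 14 | (3S,4S)-3-(4-bromo-3-methoxybenzyl)-4-(3,4-dimethoxybenzyl)dihydrofuran-2(3H)-one | COc1ccc(C[C@@H]2COC(=O)[C@H]2Cc2ccc(Br)c(OC)c2)cc1OC
F2 | step 16 | 3-(ArBO)-6-(LacCH2)-2-(trimethylsilyloxy)cyclohexa-1,3-diene | C[Si](C)(C)OC1=CC(C[C@@H]2C(=O)OC[C@H]2Cc2ccc(OC)c(OC)c2)CC=C1Oc1cc(C[C@@H]2C(=O)OC[C@H]2Cc2ccc(OC)c(OC)c2)cc(OC)c1OCc1ccccc1
F3 | step 13 | tert-butyl (ArBO)acetate | COc1ccc(C[C@@H]2COC(=O)[C@H]2Cc2cc(OCC(=O)OC(C)(C)C)c(OCc3ccccc3)c(OC)c2)cc1OC
F4 | step 13 | (ArBO)acetic acid | COc1ccc(C[C@@H]2COC(=O)[C@H]2Cc2cc(OCC(=O)O)c(OCc3ccccc3)c(OC)c2)cc1OC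
F5 | step 13 | 1-[(ArBO)acetyl]imidazole | COc1ccc(C[C@@H]2COC(=O)[C@H]2Cc2cc(OCC(=O)n3ccnc3)c(OCc3ccccc3)c(OC)c2)cc1OC
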